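**Retrosynthetic overview**
1. Target 17 ⇒ E-selective cross-metathesis at C3′=C4′: bicyclic diene 8 + (R)-2-methylbut-3-enoic acid 16 (C2′ comes from an Evans deconjugative methylation).
2. Diene 8 ⇒ terminal alkyne 5: Zr-catalysed methylalumination and Pd vinylation build the (5′E)-trisubstituted olefin and the diene in one flask.
3. Alkyne 5 ⇒ acyclic trienyne 4: one enantioselective proton-initiated polyene cascade closes ring A (C4–C5 bond), then ring B (C9–C10 bond), and ends by loss of H-9 to give the C8=C9 olefin; C5 and C10 are set here.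
4. Trienyne 4 ⇒ (2E,6E)-farnesyl bromide 1 + propargyl bromide 2.

Assumption: the SMILES is read as the normal-labdane antipode (ring 4aS,8aS = 10β-methyl/5α-H) with 2′R, 3′E, 5′E in the acid chain; ring atoms carry labdane numbers (C5, C8, C9, C10) and side-chain atoms the primed locants of the octadienoic acid name.

**Step 1**
Reactants: 1 (2E,6E)-farnesyl bromide; 2 propargyl bromide
Product: 4 (5E,9E)-6,10,14-trimethylpentadeca-5,9,13-trien-1-yne, via allenylmagnesium bromide 3 (not isolated)
Conditions: 2, Mg, HgCl2 (cat.), Et2O, 0 °C; then 1, Et2O, −20 °C → rt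
Reagents that add atoms: none
Why: Grignard coupling with a primary allylic bromide, in which the allenylmagnesium species reacts through its γ-carbon (SE2′) to give the propargyl product and attacks the unhindered CH2Br carbon of 1 (SN2), so both E-olefins are untouched and no stereocentre is formed.

**Step 2**
Reactants: 4 (5E,9E)-6,10,14-trimethylpentadeca-5,9,13-trien-1-yne
Product: 5 (4aS,8aS)-5-(but-3-yn-1-yl)-1,1,4a,6-tetramethyl-1,2,3,4,4a,7,8,8a-octahydronaphthalene
Conditions: confined chiral IDPi Brønsted acid (5 mol%, the antipode that gives natural (−)-ambrox from homofarnesol), (CF3)3COH, −10 °C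
Reagents that add atoms: none
Why: Proposed new method: a Brønsted-acid-initiated cationic polyene bicyclisation (Stork–Eschenmoser) in which the confined acid protonates only the accessible terminal isopropylidene olefin on one face, the E,E-triene folds chair–chair so that C10–Me and H-5 become trans and C5/C10 are set as 4aS,8aS, the tertiary C8 cation loses the axial H-9 (Zaitsev; any Δ7 or exocyclic isomer is re-protonated and funnels to the hindered tetrasubstituted olefin), and the terminal alkyne, orders of magnitude less nucleophilic than a trisubstituted olefin, stays a spectator; the closest known reaction types are the IDPi-catalysed cyclisation of homofarnesol to (−)-ambrox and the chiral Lewis-acid-assisted Brønsted acid cyclisation of homo(polyprenyl)arenes.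

**Step 3**
Reactants: 5 (4aS,8aS)-5-(but-3-yn-1-yl)-1,1,4a,6-tetramethyl-1,2,3,4,4a,7,8,8a-octahydronaphthalene
Product: 8 (4aS,8aS)-1,1,4a,6-tetramethyl-5-[(3E)-3-methylhexa-3,5-dien-1-yl]-1,2,3,4,4a,7,8,8a-octahydronaphthalene, via alkenyldimethylalane 6 (not isolated), via alkenylzinc chloride 7 (not isolated)
Conditions: Me3Al (2.5 eq), Cp2ZrCl2 (25 mol%), CH2Cl2, 0 °C → rt; then ZnCl2 (1 eq), Pd(PPh3)4 (5 mol%), CH2=CHBr (3 eq), THF, rt
Reagents that add atoms: trimethylaluminium C[Al](C)C; vinyl bromide C=CBr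
Why: Negishi Zr-catalysed methylalumination adds Me and Al syn with Me on the internal carbon, which fixes the 5′E olefin, and the Pd/Zn Negishi alkenyl–alkenyl coupling proceeds with retention; the tetrasubstituted ring olefin is inert to both.

**Step 4**
Reactants: 9 (R)-4-benzyl-2-oxazolidinone; 10 (E)-but-2-enoyl chloride
Product: 12 (R)-4-benzyl-3-[(E)-but-2-enoyl]oxazolidin-2-one, via N-lithio oxazolidinone 11 (not isolated)
Conditions: n-BuLi, THF, −78 °C; then 10, −78 → 0 °C
Reagents that add atoms: none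
Why: Standard N-acylation of the lithiated Evans auxiliary by the acid chloride; no new stereocentre.

**Step 5**
Reactants: 12 (R)-4-benzyl-3-[(E)-but-2-enoyl]oxazolidin-2-one
Product: 14 (R)-4-benzyl-3-[(R)-2-methylbut-3-enoyl]oxazolidin-2-one, via sodium dienolate 13 (not isolated)
Conditions: NaHMDS (1.05 eq), THF, −78 °C; then MeI (3 eq), −78 °C
Reagents that add atoms: methyl iodide CI
Why: Evans deconjugative alkylation, in which γ-deprotonation gives the chelated (Z)-dienolate and MeI attacks the α-carbon on the face opposite the benzyl group, setting the future C2′ as R (the minor diastereomer is removed by chromatography).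

**Step 6**
Reactants: 14 (R)-4-benzyl-3-[(R)-2-methylbut-3-enoyl]oxazolidin-2-one
Product: 16 (R)-2-methylbut-3-enoic acid, via lithium peroxycarboxylate 15 (not isolated)
Conditions: LiOH, H2O2, THF/H2O (3:1), 0 °C; then Na2SO3; then HCl to pH 2
Reagents that add atoms: hydrogen peroxide OO
Why: Hydroperoxide cleavage of the Evans imide attacks the exocyclic carbonyl at 0 °C without α-epimerisation or olefin migration, and sulfite reduces the peracid to the acid while the auxiliary is recovered.

**Step 7**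
Reactants: 8 (4aS,8aS)-1,1,4a,6-tetramethyl-5-[(3E)-3-methylhexa-3,5-dien-1-yl]-1,2,3,4,4a,7,8,8a-octahydronaphthalene; 16 (R)-2-methylbut-3-enoic acid (3 eq)
Product: 17 (2R,3E,5E)-2,6-dimethyl-8-[(4aS,8aS)-2,5,5,8a-tetramethyl-3,4,4a,5,6,7,8,8a-octahydronaphthalen-1-yl]octa-3,5-dienoic acid
Conditions: Hoveyda–Grubbs II (7.5 mol%), 1,4-benzoquinone (10 mol%), CH2Cl2, 40 °C
Reagents that add atoms: none
Why: Ru-catalysed olefin cross-metathesis occurs only at the monosubstituted terminus of the diene because the trisubstituted C5′=C6′ and tetrasubstituted C8=C9 olefins are too hindered, the α-branched partner and diene conjugation favour the 3′E olefin, and the neutral conditions with benzoquinone (which suppresses Ru–H olefin migration) leave C2′ untouched.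

**Compound list**
1 | (2E,6E)-farnesyl bromide, (2E,6E)-1-bromo-3,7,11-trimethyldodeca-2,6,10-triene | CC(C)=CCC/C(C)=C/CC/C(C)=C/CBr | starting material
2 | propargyl bromide, 3-bromoprop-1-yne | C#CCBr | starting material
3 | allenylmagnesium bromide | C=C=C[Mg]Br | intermediate (not isolated)
4 | (5E,9E)-6,10,14-trimethylpentadeca-5,9,13-trien-1-yne | CC(C)=CCC/C(C)=C/CC/C(C)=C/CCC#C | intermediate
5 | (4aS,8aS)-5-(but-3-yn-1-yl)-1,1,4a,6-tetramethyl-1,2,3,4,4a,7,8,8a-octahydronaphthalene | CC1=C(CCC#C)[C@@]2(C)CCCC(C)(C)[C@@H]2CC1 | intermediate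
6 | dimethyl{(1E)-2-methyl-4-[(4aS,8aS)-2,5,5,8a-tetramethyl-3,4,4a,5,6,7,8,8a-octahydronaphthalen-1-yl]but-1-en-1-yl}alane | CC1=C(CC/C(C)=C/[Al](C)C)[C@@]2(C)CCCC(C)(C)[C@@H]2CC1 | intermediate (not isolated)
7 | chloro{(1E)-2-methyl-4-[(4aS,8aS)-2,5,5,8a-tetramethyl-3,4,4a,5,6,7,8,8a-octahydronaphthalen-1-yl]but-1-en-1-yl}zinc | CC1=C(CC/C(C)=C/[Zn]Cl)[C@@]2(C)CCCC(C)(C)[C@@H]2CC1 | intermediate (not isolated)
8 | (4aS,8aS)-1,1,4a,6-tetramethyl-5-[(3E)-3-methylhexa-3,5-dien-1-yl]-1,2,3,4,4a,7,8,8a-octahydronaphthalene | CC1=C(CC/C(C)=C/C=C)[C@@]2(C)CCCC(C)(C)[C@@H]2CC1 | intermediate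
9 | (R)-4-benzyl-2-oxazolidinone | O=C1N[C@H](Cc2ccccc2)CO1 | starting material
10 | (E)-but-2-enoyl chloride (crotonyl chloride) | C/C=C/C(Cl)=O | starting material
11 | lithium (R)-4-benzyl-2-oxooxazolidin-3-ide | [Li]N1[C@H](Cc2ccccc2)COC1=O | intermediate (not isolated)
12 | (R)-4-benzyl-3-[(E)-but-2-enoyl]oxazolidin-2-one | C/C=C/C(=O)N1[C@H](Cc2ccccc2)COC1=O | intermediate
13 | sodium (1Z)-1-[(R)-4-benzyl-2-oxooxazolidin-3-yl]buta-1,3-dien-1-olate | [Na+].[O-]/C(=C\C=C)N1[C@H](Cc2ccccc2)COC1=O | intermediate (not isolated)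
14 | (R)-4-benzyl-3-[(R)-2-methylbut-3-enoyl]oxazolidin-2-one | C=C[C@@H](C)C(=O)N1[C@H](Cc2ccccc2)COC1=O | intermediate
15 | lithium (R)-2-methylbut-3-eneperoxoate | C=C[C@@H](C)C(=O)O[O-].[Li+] | intermediate (not isolated)
16 | (R)-2-methylbut-3-enoic acid | C=C[C@@H](C)C(=O)O | intermediate
17 | (2R,3E,5E)-2,6-dimethyl-8-[(4aS,8aS)-2,5,5,8a-tetramethyl-3,4,4a,5,6,7,8,8a-octahydronaphthalen-1-yl]octa-3,5-dienoic acid | CC1=C(CC/C(C)=C/C=C/[C@@H](C)C(=O)O)[C@@]2(C)CCCC(C)(C)[C@@H]2CC1 | target

**Step count**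
Total: 7 steps. Longest linear sequence: 4 steps (1 → 2 → 3 → 7, or 4 → 5 → 6 → 7).

**Steps most likely to fail**

Step 2 (cyclisation) is the highest risk. The substrate has no polar group to anchor it in the catalyst, so the ee may be lower than for homofarnesol, and any minor enantiomer of 5 ends up as a hard-to-separate diastereomer of 17. Proton loss may also give Δ7 or exocyclic isomers, and the alkyne may take part to some extent. The fallback sets out from 1 and comes back at 5, and it changes the terminating event from proton loss to capture of the C8 cation by a carbonyl oxygen. Compound 1 alkylates ethyl acetoacetate (NaOEt, EtOH) to give ethyl (4E,8E)-2-acetyl-5,9,13-trimethyltetradeca-4,8,12-trienoate F1. Saponification and decarboxylation (aq. KOH, then H3O+, 60 °C) give (5E,9E)-6,10,14-trimethylpentadeca-5,9,13-trien-2-one F2. The same chiral acid, or a squalene–hopene cyclase (which is known to accept this substrate type), cyclises F2 to sclareol oxide F3, so the ring oxygen now fixes where the cation ends. TsOH in wet toluene at 80 °C reopens F3 through the C8 cation under equilibrating conditions to 4-[(4aS,8aS)-2,5,5,8a-tetramethyl-3,4,4a,5,6,7,8,8a-octahydronaphthalen-1-yl]butan-2-one F4. Kinetic enol phosphate formation (LDA, then ClP(O)(OEt)2) gives diethyl 4-[(4aS,8aS)-2,5,5,8a-tetramethyl-3,4,4a,5,6,7,8,8a-octahydronaphthalen-1-yl]but-1-en-2-yl phosphate F5, and elimination with LDA gives 5.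

Step 7 (cross-metathesis on a conjugated diene) is the second risk. Possible problems are an E/Z mixture at C3′=C4′, truncation by attack at the internal olefin, homodimers, and Ru–H isomerisation of the β,γ-unsaturated acid. The fallback sets out from 5 (and uses 16) and comes back at 17, and it makes the diene by sp2–sp2 coupling instead of metathesis. Carboalumination of 5 as in step 3, then iodinolysis of 6 (I2, THF, −30 °C), gives (4aS,8aS)-5-[(3E)-4-iodo-3-methylbut-3-en-1-yl]-1,1,4a,6-tetramethyl-1,2,3,4,4a,7,8,8a-octahydronaphthalene F6. Cross-metathesis of 16 with vinylboronic acid pinacol ester, a simple and reactive partner, gives (2R,3E)-2-methyl-4-(4,4,5,5-tetramethyl-1,3,2-dioxaborolan-2-yl)but-3-enoic acid F7. Suzuki–Miyaura coupling of F6 with F7 (Pd(PPh3)4, aq. K3PO4, THF, rt) and acidification give 17; the acid is a carboxylate during the coupling, so C2′ cannot enolise.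

Step 1 (Grignard coupling) is the third risk. The allenyl reagent can give some allenic product and some SN2′ attack on 1, and these isomers are hard to remove from 4. The fallback sets out from 1 and comes back at 4, and it uses a masked, regiochemically defined C3 nucleophile with a later deprotection. 1-(Trimethylsilyl)propyne is lithiated (n-BuLi, THF, −78 °C) and alkylated with 1 to give trimethyl[(5E,9E)-6,10,14-trimethylpentadeca-5,9,13-trien-1-yn-1-yl]silane F8, and K2CO3 in MeOH removes the silyl group to give 4.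

**Further compounds**
F1 | step 2 | ethyl (4E,8E)-2-acetyl-5,9,13-trimethyltetradeca-4,8,12-trienoate | CC(C)=CCC/C(C)=C/CC/C(C)=C/CC(C(C)=O)C(=O)OCC
F2 | step 2 | (5E,9E)-6,10,14-trimethylpentadeca-5,9,13-trien-2-one (E,E-farnesylacetone) | CC(C)=CCC/C(C)=C/CC/C(C)=C/CCC(C)=O
F3 | step 2 | sclareol oxide, (5S,8R,9R,10S)-8,13-epoxy-14,15-dinorlabd-12-ene | CC1=CC[C@H]2[C@](C)(O1)CC[C@H]3C(C)(C)CCC[C@]23C
F4 | step 2 | 4-[(4aS,8aS)-2,5,5,8a-tetramethyl-3,4,4a,5,6,7,8,8a-octahydronaphthalen-1-yl]butan-2-one | CC1=C(CCC(C)=O)[C@@]2(C)CCCC(C)(C)[C@@H]2CC1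
F5 | step 2 | diethyl 4-[(4aS,8aS)-2,5,5,8a-tetramethyl-3,4,4a,5,6,7,8,8a-octahydronaphthalen-1-yl]but-1-en-2-yl phosphate | CC1=C(CCC(=C)OP(=O)(OCC)OCC)[C@@]2(C)CCCC(C)(C)[C@@H]2CC1
F6 | step 7 | (4aS,8aS)-5-[(3E)-4-iodo-3-methylbut-3-en-1-yl]-1,1,4a,6-tetramethyl-1,2,3,4,4a,7,8,8a-octahydronaphthalene | CC1=C(CC/C(C)=C/I)[C@@]2(C)CCCC(C)(C)[C@@H]2CC1
F7 | step 7 | (2R,3E)-2-methyl-4-(4,4,5,5-tetramethyl-1,3,2-dioxaborolan-2-yl)but-3-enoic acid | CC1(C)OB(/C=C/[C@@H](C)C(=O)O)OC1(C)C
F8 | step 1 | trimethyl[(5E,9E)-6,10,14-trimethylpentadeca-5,9,13-trien-1-yn-1-yl]silane | CC(C)=CCC/C(C)=C/CC/C(C)=C/CCC#C[Si](C)(C)C
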